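**The vessel.** The vessel is closed and keeps its volume, so whatever is charged as Ry stays in it, and I can keep a balance in percent of the charge.

| flask | Ry | remark | time |
|---|---|---|---|
| summer | 12 mM | run made earlier |  |
| autumn | 17 mM | run made earlier |  |
| north-east | 23 mM |  | 1.5 h |
| south-east | 23 mM |  | 5.0 h |

- summer (time / min: Uj / %, Ry / %, Ej / %): 10.0: 1.6, 75.6, 21.1; 25.0: 8.3, 50.5, 37.2; 50.0: 24.5, 24.9, 41.0; 80.0: 41.6, 10.9, 31.9
- autumn (time / min: Uj / %, Ry / %, Ej / %): 10.0: 1.3, 76.1, 21.5; 25.0: 9.0, 49.8, 37.7; 50.0: 25.0, 25.7, 40.5; 80.0: 41.2, 10.7, 31.2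

(readings scatter by 0.3 percentage points)

* which of these there is most of at the end, counted by the Ry in it, north-east (Uj / Ej / Ry)
* which of these there is most of at the end, counted by the Ry in it, south-east (Uj / Ej / Ry)
* final amount of the leader among these, as a percentage of the Ry charged, in north-east
* final amount of the leader among these, as a percentage of the Ry charged, in south-east

**The number.** In the summer run at 80.0 min, Ry and Ej together leave 57.2% of the charge past Ej, but Uj reads 41.6%. Uj over that share, averaged between the summer and autumn readings at that time, comes to 0.718. This is my number: the kept share s, Uj divided by all that has gone past Ej, a selectivity.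

**Is it enough?** At 50.0 min the same ratio reads 0.718 in summer and 0.740 in autumn. I take that spread for scatter. At 25.0 min the summer ratio reads 0.675, which is less than s, so I use s for late times and not for the early readings. Going from cRy 12 mM to 17 mM shows no trend, so I carry s to 23 mM. But s tells what becomes of material that has passed, not how much has passed, so I need a clock. The summer Ry gives a first-order constant of 0.0277 min⁻¹. The balance between its last two readings gives a loss constant for Ej of 0.0211 min⁻¹. The two first-order steps in a row integrate in closed form.

**My reckoning.** In north-east at 1.5 h, I get Ry 8.26% and Ej 28.1%, so Uj is s times the rest, 45.7%, and it leads. In south-east at 5.0 h, I get Ej 0.641%, so I reckon that Uj leads with 71.3%.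

**The forecast.** The forecast also names Uj in north-east and Uj in south-east, at 46% and 71%, holding that “the rest goes to something unseen”.

**The result.** North-east gives Uj at 46.5% and south-east gives Uj at 70.2%, Dz counted in.

    Ry → Ej (k = 4.60 × 10⁻⁴ s⁻¹)
    Ej ⇌ Uj (K = 1.10, k = 2.80 × 10⁻⁴ s⁻¹)
    Ej → Qe (k = 1.00 × 10⁻⁴ s⁻¹)
    Dz ⇌ Uj, rate k4*(cs4 - [Uj]) while solid is left; crystals form when [Uj] > cs4 (solubility = 0.350 mM, k = 0.00910 s⁻¹)

South-east holds 28.2% of Qe at 5.00 h, and its kept share reads 0.713. North-east, read instead at 2.5 h, has Ry 1.59% and Ej 11.0% left, so s gives 62.8%, and that flask holds Uj 63.1%.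

Readings and results stem from a simulated flask with made-up constants; scatter was added.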